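## Structural features

The target is a germacranolide: a ten-membered carbocycle C1–C10 carrying a trans-fused α-methylene-γ-butyrolactone on the C6–C7 bond (lactone oxygen on C6; C11 on C7, with methylene C13 and carbonyl C12). Two trisubstituted ring alkenes, C1=C10 (formyl C14 on C10) and C4=C5 (hydroxymethyl C15 on C4), are both ring-cis (C2 and C9 on one side of C1=C10, C3 and C6 on one side of C4=C5). They are joined only through the C2–C3 ethano unit. Four contiguous stereocentres run C6(R), C7(S), C8(S), C9(S): in the zigzag C5–C10, O6 and the C11 branch are syn, C11 and O8 anti, O8 and O9 syn; O8 carries a methacrylate and O9 an acetate. The fragile groups are two ester Michael acceptors (α-methylene lactone, methacrylate), an enal, and vicinal esters that can migrate; the lactone could also close on O8 instead of O6. The real difficulty is a medium ring with two geometry-defined trisubstituted alkenes beside a dense oxygenated tetrad, plus the need to tell apart four primary allylic positions (C2, C3, C14, C15) and three secondary oxygens. The key step uses the fact that C2 and C3 are both allylic methylenes and that C2–C3 is the one ring bond remote from every stereocentre and heteroatom: a C2 sulfonyl carbanion is alkylated by the C3 allylic bromide of the same chain.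

## Logic of the disconnections

46 is taken back, without cutting a skeletal bond, to the fully protected ring 37 through 45, 42, 41, 40, 39 and 38. The lactone C12(=O)–O6 and the C14 formyl group become silyl ethers of the 6,12-diol and of C14–OH; the ester bonds at O8 and O9 become a PMB and a TES ether. The reason is that two Michael acceptors, an enal and two esters cannot pass a carbanion ring closure or a hydride desulfonylation. The gain is a polyether whose only reactive sites are isolated alkenes. The demand is a fixed order of unmasking (PMB, TES, three TBS, TBDPS) and one oxidation that takes C12 to the lactone and C14 to the aldehyde while O15 stays silylated and O8 is already acylated, so that only the 6,12-lactone can close.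

37 comes from 36 by exchange of the C2 sulfonyl group for hydrogen, and 36 is cut at C2–C3 to the open chain 34. This bond is flanked by two alkenes and by no stereocentre; both carbons are allylic, so C3 can be the electrophile (bromide) and C2, once sulfonylated, the nucleophile. The gain is that a ten-membered ring is exchanged for a chain in which both alkene geometries and all four stereocentres already exist; the closure creates nothing that must be controlled. 34 and 36 carry the target's spatial arrangement at C6–C9 and both ring-cis alkenes; the descriptor at C7 reads R only because the TBS ether on O6 changes the CIP ranking. The demand is α-alkylation of the allyl anion, SN2 at C3, high dilution, and a C–S cleavage that does not move C1=C10. For the last point a palladium hydride substitution is planned instead of a dissolving metal, because the allyl anion a dissolving metal would release has two β-oxygens (O9, O14).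

34 is simplified by three functional-group cuts to 26: C3–Br back to 32, the C2–S bond back to 29 and 28 (through 31), and C3–C4 back to carbon monoxide and the C4–I bond of 26 (through 27). C2 and C3 are like groups and can only be told apart if they are never free alcohols at the same time; carrying C3 as an ester while C2 is unmasked and sulfonylated does this without an extra protecting group. The demand is that the carbonylation precedes the sulfone (zerovalent palladium would ionise an allylic sulfone) and that the primary TES ether on O2 leaves before the secondary one on O9.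

26 (through 25) is cut at C9–C10 into 19 and 23. C9 is a carbinol carbon on an alkene carbon, so the bond is an alkenylmetal–aldehyde addition, and the PMB ether on O8 of 19 can chelate. This fixes the protecting-group placement: the chelating ether must sit on O8 to give the 8,9-syn relation, and the new O9 is then silylated. The gain is that C1=C10, with C14 and C2, arrives as one stereodefined piece. The demand is chelation control (9S) and retention of alkene geometry through iodine–lithium exchange.

19 is traced through 18, 17 and 16 to 14, which is cut at C5–C6 into 10 and 12. The C4–I and C5–H bonds of 16 come from hydroalumination–iodination of the alkyne in 14; the PMB ether on O8 of 18 comes from hydride opening of the acetal in 17. The ring-cis C4=C5 geometry is exactly the anti-addition geometry of an alkoxide-directed hydroalumination. The gain is a three-carbon alkyne and an aldehyde with two stereocentres. The demand is Felkin–Anh selectivity at C6 and regioselective acetal opening.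

10 comes from 8 through 9 (oxidative acetal formation from the PMB ether and O8–H, then oxidation of C6), and 8 is cut at C7–C11 into 4 and 6. An SN2 opening of a trans-epoxide gives the anti C7/C8 relation with the absolute configuration of a catalytic asymmetric epoxidation. The gain is two achiral four- and three-carbon pieces. The demand is attack at C7 rather than C8 and a 2-metalloallyl ether that survives until it is transmetalated.

4 goes back through 3 and 2 to 1; 23 goes back through 22 and 20 to 1; 6 goes back to 5 and 12 to 11. Compound 1 supplies C6–C9 and, a second time, C2–C1–C10–C14: hydroalumination of its mono-ethers gives the E-alkene on protonation or the Z-iodide on iodination. The demand is mono-protection of a symmetrical diol, done statistically with excess 1.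

## Other disconnections considered

Alternative 1: The cut is double, C4–C5 and C8–C9, with C15 held as a one-carbon ketone bridge between C4 and C9. In the forward sense the Cr(CO)3 complex A1 of a 3-substituted tropone (C15, C9, C10, C1–C4) and the (E)-bis(silyloxy)diene A2 (C5–C8) would join on the metal face in an endo [6π+4π] cycloaddition to the bicyclo[4.4.1]undecatrienone A3.
- In its favour: two ring bonds and the whole carbocycle form in one step without high dilution; the endo mode should set O8 relative to C9; the bridge is a latent source of both C15 and O9 (oxygen insertion on the C9 side, then cleavage).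
- Where it is better: on ring construction it is the better plan, with fewer steps to a ten-membered ring and no entropic penalty.
- Against it here: A3 would be racemic without an auxiliary or resolution, whereas the chosen route takes its absolute configuration from a catalytic epoxidation. An unsymmetrical triene and an unsymmetrical diene pose a head-to-head/head-to-tail problem. After the cycloaddition C4 is sp3 and the ring holds a C1=C10/C2=C3 diene, so C2=C3 must be saturated selectively, C4=C5 introduced ring-cis, the C6 ketone reduced, C7 protonated with the right sense, C13 added, and the oxygen insertion must choose between two similar allylic bridgeheads.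
- Comparison: mechanistically it is a metal-templated pericyclic step against an ionic SN2 closure. Structurally it builds the ring first and the alkenes and C6/C7 afterwards, the reverse of the chosen order. The step gain at ring formation is likely to be spent on these corrections, and stoichiometric chromium is a drawback.

Alternative 2: The cut runs through the C4=C5 alkene, at C5–C6 and C3–C4, and closes no ring. Forward, Ni(COD)2 would join the C6 aldehyde A4, the alkyne 12 and the alkylzinc iodide A5 (C1–C3, C1 masked as a dioxolane): oxidative cyclisation forms C5–C6, alkyl transfer forms C3–C4, and the product is the allylic alcohol A6.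
- In its favour: one step makes the trisubstituted alkene with C3 and C6 cis (syn addition across the alkyne), the C6 carbinol and the C3–C4 bond, and brings in C1–C3.
- Where it is equal or better: the chosen route needs four steps for this region (9, 10, 19, 22), so here it is the better plan in step economy. It is also better in having C12 at the ester level, so the lactone could close on O6 without a late oxidation. Its geometry control is the equal of hydroalumination–iodination.
- Against it here: C6 would rest on substrate induction from C7 in the nickel metallacycle, which is harder to predict. An sp3 organozinc with β-hydrogens can transfer hydride instead of alkyl. The C6 hydroxyl beside the C12 ester would lactonise early and put an enolisable lactone through the later steps. Above all, the ring stays open: with C2–C3 already formed, closure would have to occur at C9–C10 or C1=C10, that is, at a stereocentre or at an alkene whose ring-cis geometry would then be decided during macrocyclisation.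
- Comparison: mechanistically it is an organonickel multicomponent coupling that sets geometry by syn addition; the chosen plan sets it by anti hydroalumination and keeps the ring closure free of any selectivity demand. Its saving of about three steps on the eastern alkene would be set against a harder ring closure.

Alternative 3: The cut is transannular, C1–C6. Forward, the bicyclic C1–C6 epoxy C10-ketone A7 would condense with p-toluenesulfonylhydrazide and fragment (Eschenmoser–Tanabe) with loss of N2 and sulfinate to the cyclodec-4-en-1(10)-yn-6-one A8.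
- In its favour: the ten-membered ring is released from a six–six bicycle without high dilution, driven by N2 loss. C7–C9 can be set on a cyclohexane with conformational control. C4=C5 is ring-cis by its origin in a cyclohexene, and the C1≡C10 alkyne offers a syn-addition entry to the ring-cis C1=C10 alkene.
- Where it is equal or better: on the ring-forming event itself it is the equal or the better of the chosen plan.
- Against it here: a cyclodecyne that also holds a cis-alkene is strained. A7 needs a tetrasubstituted epoxide at the ring fusion of a dense decalinone and has an α-alkoxy ketone (O9 beside C10) that invites elimination during hydrazone formation. After fragmentation, C14 must be added regioselectively at C10, the C6 enone reduced stereoselectively inside the ring, and C13 introduced.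
- Comparison: structurally it hides the medium ring in a decalin, and mechanistically it is a fragmentation rather than a bond-forming closure. In step count the enantioselective route to A7 and the post-fragmentation work are unlikely to undercut the chosen sequence, and more steps would run on the strained ring.

Key step: step 24

Assumption: locants C1–C15 and the descriptors quoted for chain and ring intermediates refer to the germacranolide numbering. PMB = 4-methoxybenzyl, TBS = tert-butyldimethylsilyl, TES = triethylsilyl, TBDPS = tert-butyldiphenylsilyl. The acetal carbon of 9, 10 and 14–17, C12 of 44 and C2 of 36 are epimer mixtures of no consequence and are drawn without configuration.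

## Steps

Step 1
Reactants: 1 but-2-yne-1,4-diol
Product: 2 4-(PMB-oxy)but-2-yn-1-ol
Conditions: NaH (1 equiv), 1 (3 equiv), PMBCl, Bu4NI (cat.), THF/DMF, 0 °C → rt
Reagents that add atoms: 4-methoxybenzyl chloride, COc1ccc(CCl)cc1
Why: Williamson etherification; the excess of the cheap diol keeps bis-alkylation low and is washed out with water.

Step 2
Reactants: 2 4-(PMB-oxy)but-2-yn-1-ol
Product: 3 (E)-4-(PMB-oxy)but-2-en-1-ol
Conditions: NaAlH2(OCH2CH2OCH3)2, THF, 0 °C → rt
Reagents that add atoms: none
Why: Alkoxide-directed trans-hydroalumination of the propargylic alcohol; protonolysis of the alkenylalanate gives the E-allylic alcohol.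

Step 3
Reactants: 3 (E)-4-(PMB-oxy)but-2-en-1-ol
Product: 4 [(2R,3R)-3-(PMB-oxymethyl)oxiran-2-yl]methanol
Conditions: Ti(OiPr)4 (10 mol %), D-(−)-diethyl tartrate (12 mol %), t-BuOOH, 4 Å molecular sieves, CH2Cl2, −20 °C
Reagents that add atoms: tert-butyl hydroperoxide, CC(C)(C)OO
Why: Katsuki–Sharpless asymmetric epoxidation of an E-allylic alcohol; the D-tartrate ligand should give the (2R,3R)-epoxide, which fixes C8 directly and C7 after inversion.

Step 4
Reactants: 5 2-bromoprop-2-en-1-ol
Product: 6 2-bromoallyl TBS ether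
Conditions: TBSCl, imidazole, DMF, 0 °C → rt
Reagents that add atoms: tert-butyldimethylsilyl chloride, CC(C)(C)[Si](C)(C)Cl
Why: Standard silylation of a primary alcohol.

Step 5
Reactants: 6 2-bromoallyl TBS ether; 4 [(2R,3R)-3-(PMB-oxymethyl)oxiran-2-yl]methanol
Product: 8 (2S,3S)-2-[3-(TBS-oxy)prop-1-en-2-yl]-4-(PMB-oxy)butane-1,3-diol, via alkenyllithium 7 (not isolated)
Conditions: 6, t-BuLi (2 equiv), Et2O, −78 °C; MgBr2·OEt2; CuI (10 mol %); then 4 as its bromomagnesium alkoxide (MeMgBr, THF), −40 → 0 °C
Reagents that add atoms: none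
Why: Copper-catalysed SN2 opening of the 2,3-epoxy alcohol at C7 (C2 of the epoxy alcohol), the usual site for organocopper reagents when the alkoxide directs. Inversion at C7 of the trans-epoxide gives the anti relation between the C7 alkenyl branch and O8; C8 is untouched. The lithium reagent is kept at −78 °C and transmetalated at once to avoid silyl migration or loss of silyloxide.

Step 6
Reactants: 8 (2S,3S)-2-[3-(TBS-oxy)prop-1-en-2-yl]-4-(PMB-oxy)butane-1,3-diol
Product: 9 (2S)-3-(TBS-oxymethyl)-2-[(4S)-2-(4-methoxyphenyl)-1,3-dioxolan-4-yl]but-3-en-1-ol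
Conditions: DDQ (1.2 equiv), 4 Å molecular sieves, CH2Cl2, 0 °C
Reagents that add atoms: none
Why: DDQ oxidises the PMB ether to an oxocarbenium ion, which under anhydrous conditions is trapped by the neighbouring O8–H as the five-membered 4-methoxybenzylidene acetal. This protects O8 and O9 and stores the PMB group for later transfer to O8; the primary C6 alcohol stays free.

Step 7
Reactants: 9 (2S)-3-(TBS-oxymethyl)-2-[(4S)-2-(4-methoxyphenyl)-1,3-dioxolan-4-yl]but-3-en-1-ol
Product: 10 (2R)-3-(TBS-oxymethyl)-2-[(4S)-2-(4-methoxyphenyl)-1,3-dioxolan-4-yl]but-3-enal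
Conditions: Dess–Martin periodinane, NaHCO3, CH2Cl2, 0 °C
Reagents that add atoms: none
Why: Dess–Martin oxidation under buffered, non-basic conditions; the β,γ-unsaturated α-branched aldehyde is used at once so that it neither epimerises nor conjugates.

Step 8
Reactants: 11 prop-2-yn-1-ol
Product: 12 TBDPS prop-2-yn-1-yl ether
Conditions: TBDPSCl, imidazole, CH2Cl2, 0 °C → rt
Reagents that add atoms: tert-butyldiphenylsilyl chloride, CC(C)(C)[Si](Cl)(c1ccccc1)c1ccccc1
Why: Standard silylation; TBDPS is chosen for O15 because it must outlast every other silyl ether.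

Step 9
Reactants: 12 TBDPS prop-2-yn-1-yl ether; 10 (2R)-3-(TBS-oxymethyl)-2-[(4S)-2-(4-methoxyphenyl)-1,3-dioxolan-4-yl]but-3-enal
Product: 14 (6S,7S,8S)-propargylic alcohol TBDPSO–C15H2–C4≡C5–C6H(OH)–C7H[C(=CH2)CH2OTBS]–C8H–C9H2 with O8/O9 as 4-methoxybenzylidene acetal, via lithium acetylide 13 (not isolated)
Conditions: 12, n-BuLi, THF, −78 °C; then 10, −78 °C
Reagents that add atoms: none
Why: Acetylide addition under Felkin–Anh control: with the C8 dioxolane carbon as the large group and the alkenyl branch as the medium group, attack anti to C8 places O6 syn to the C7 branch, and the β-oxygen dipole (1,3-anti preference) points the same way. The low temperature and the weakly basic acetylide keep the aldehyde from conjugating; the minor C6 epimer is removed by chromatography.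

Step 10
Reactants: 14 (6S,7S,8S)-propargylic alcohol
Product: 16 (6S,7S,8S)-(Z)-C4 iodide I–C4(CH2OTBDPS)=C5H–C6H(OH)– with the rest as in 14, via cyclic alkenylalanate 15 (not isolated)
Conditions: NaAlH2(OCH2CH2OCH3)2, THF, 0 °C; EtOAc; then I2, THF, −78 → 0 °C
Reagents that add atoms: iodine, II
Why: Alkoxide-directed trans-hydroalumination puts hydride on C5 and aluminium on C4 in a five-membered alanate, and iodinolysis proceeds with retention. Iodine therefore ends cis to C6, which fixes the ring-cis C4=C5 geometry once iodine is replaced by C3.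

Step 11
Reactants: 16 (6S,7S,8S)-(Z)-C4 iodide C6 alcohol
Product: 17 (6S,7R,8S)-C6 TBS ether of 16
Conditions: TBSOTf, 2,6-lutidine, CH2Cl2, −78 °C
Reagents that add atoms: tert-butyldimethylsilyl triflate, CC(C)(C)[Si](C)(C)OS(=O)(=O)C(F)(F)F
Why: Silylation of the hindered secondary allylic alcohol with the silyl triflate at −78 °C, where the aryl acetal is inert.

Step 12
Reactants: 17 (6S,7R,8S)-C6 TBS ether
Product: 18 (6S,7R,8S)-C8 PMB ether C9 primary alcohol
Conditions: i-Bu2AlH, CH2Cl2, −78 → 0 °C
Reagents that add atoms: none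
Why: Reductive opening of the 4-methoxybenzylidene acetal: aluminium binds the less hindered primary O9 and hydride cleaves that C–O bond, so the PMB ether is left on the secondary O8 and C9–OH is freed.

Step 13
Reactants: 18 (6S,7R,8S)-C8 PMB ether C9 primary alcohol
Product: 19 (6S,7R,8S)-C9 aldehyde
Conditions: Dess–Martin periodinane, NaHCO3, CH2Cl2, 0 °C
Reagents that add atoms: none
Why: Dess–Martin oxidation; the buffered, base-free conditions protect the α-alkoxy stereocentre C8, and the aldehyde is used crude.

Step 14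
Reactants: 1 but-2-yne-1,4-diol
Product: 20 4-(TBS-oxy)but-2-yn-1-ol
Conditions: NaH (1 equiv), 1 (3 equiv), TBSCl, THF, 0 °C → rt
Reagents that add atoms: tert-butyldimethylsilyl chloride, CC(C)(C)[Si](C)(C)Cl
Why: Statistical mono-silylation of the sodium alkoxide; the excess diol is removed with water.

Step 15
Reactants: 20 4-(TBS-oxy)but-2-yn-1-ol
Product: 22 (Z)-4-(TBS-oxy)-3-iodobut-2-en-1-ol, via cyclic alkenylalanate 21 (not isolated)
Conditions: NaAlH2(OCH2CH2OCH3)2, THF, 0 °C; EtOAc; then I2, THF, −78 °C
Reagents that add atoms: iodine, II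
Why: Alkoxide-directed trans-hydroalumination and iodinolysis with retention put iodine on the carbon remote from the free hydroxyl and cis to the CH2OH group; this is the geometry that later places C2 cis to C9.

Step 16
Reactants: 22 (Z)-4-(TBS-oxy)-3-iodobut-2-en-1-ol
Product: 23 (Z)-1-(TES-oxy)-4-(TBS-oxy)-3-iodobut-2-ene
Conditions: Et3SiCl, imidazole, CH2Cl2, 0 °C
Reagents that add atoms: chlorotriethylsilane, CC[Si](Cl)(CC)CC
Why: Silylation of the primary allylic alcohol; the TES ether on O2 is the one silyl group that can later be removed first.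

Step 17
Reactants: 23 (Z)-1-(TES-oxy)-4-(TBS-oxy)-3-iodobut-2-ene; 19 (6S,7R,8S)-C9 aldehyde
Product: 25 (6S,7R,8S,9S)-C9 alcohol with C4 iodide and O2 TES ether, via alkenyllithium 24 (not isolated)
Conditions: 23, t-BuLi (2 equiv), Et2O, −78 °C; MgBr2·OEt2; then 19 premixed with MgBr2·OEt2, CH2Cl2, −78 °C
Reagents that add atoms: none
Why: Iodine–lithium exchange with retention of alkene geometry, transmetalation to magnesium and Cram-chelate addition. Magnesium bridges the aldehyde oxygen and the α-PMB ether oxygen and the alkenyl group attacks the face away from C7, giving the 8,9-syn arrangement (9S). The alkenyl iodide at C4 does not exchange with the magnesium reagent.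

Step 18
Reactants: 25 (6S,7R,8S,9S)-C9 alcohol
Product: 26 (6S,7R,8S,9S)-C9 TES ether
Conditions: Et3SiOTf, 2,6-lutidine, CH2Cl2, −78 °C
Reagents that add atoms: triethylsilyl triflate, CC[Si](CC)(CC)OS(=O)(=O)C(F)(F)F
Why: Silylation of the hindered secondary allylic alcohol; O9 must be capped before C2 is activated, because the free cis-disposed hydroxyl could otherwise close a dihydrofuran.

Step 19
Reactants: 26 (6S,7R,8S,9S)-C9 TES ether
Product: 27 (6R,7R,8S,9S)-C3 methyl ester (MeO2C on C4 cis to C6)
Conditions: PdCl2(PPh3)2 (5 mol %), CO (1 atm), Et3N, MeOH/DMF, 50 °C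
Reagents that add atoms: carbon monoxide, [C-]#[O+]; methanol, CO
Why: Alkoxycarbonylation of the alkenyl iodide: oxidative addition to zerovalent palladium, CO insertion and methanolysis, all with retention of alkene geometry, introduce C3. The ester masks the future C3 hydroxyl while C2 is converted, and the step is run before any allylic sulfone is present.

Step 20
Reactants: 27 (6R,7R,8S,9S)-C3 methyl ester
Product: 28 (6R,7R,8S,9S)-C2 primary alcohol
Conditions: PPTS (cat.), MeOH/CH2Cl2, 0 °C
Reagents that add atoms: none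
Why: Acid-catalysed methanolysis of silyl ethers is fastest for the unhindered primary allylic TES ether; the hindered secondary TES ether on O9 and the TBS and TBDPS ethers react far more slowly.

Step 21
Reactants: 28 (6R,7R,8S,9S)-C2 primary alcohol; 29 sodium benzenesulfinate
Product: 31 (6R,7R,8S,9S)-C2 phenyl sulfone C3 methyl ester, via C2 mesylate 30 (not isolated)
Conditions: MsCl, Et3N, CH2Cl2, −20 °C; then 29, DMF, 0 °C → rt
Reagents that add atoms: none
Why: SN2 displacement of the primary allylic mesylate by the soft sulfur of the sulfinate gives the allylic sulfone without transposition or change of alkene geometry.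

Step 22
Reactants: 31 (6R,7R,8S,9S)-C2 phenyl sulfone C3 methyl ester
Product: 32 (6R,7R,8S,9S)-C2 phenyl sulfone C3 allylic alcohol
Conditions: i-Bu2AlH, CH2Cl2, −78 °C
Reagents that add atoms: none
Why: 1,2-Reduction of the α,β-unsaturated ester to the primary allylic alcohol; sulfone, silyl ethers and PMB ether are inert at −78 °C.

Step 23
Reactants: 32 (6R,7R,8S,9S)-C2 phenyl sulfone C3 allylic alcohol
Product: 34 acyclic C2 phenyl sulfone C3 bromide (6R,7R,8S,9S; O6, O12, O14 TBS; O8 PMB; O9 TES; O15 TBDPS), via C3 mesylate 33 (not isolated)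
Conditions: MsCl, Et3N, THF, −40 °C; then LiBr, −40 → 0 °C
Reagents that add atoms: lithium bromide, [Li+].[Br-]
Why: Mesylation and SN2 displacement by bromide give the primary allylic bromide without transposition; Et3N is too weak a base to deprotonate the sulfone.

Step 24
Reactants: 34 acyclic C2 phenyl sulfone C3 bromide
Product: 36 ten-membered C2 phenyl sulfone (6R,7R,8S,9S; both C2 epimers), via potassium sulfonyl allyl anion 35 (not isolated)
Conditions: KN(SiMe3)2 (1.2 equiv), THF, −78 °C, 34 added over 6 h (final 1 mM); then −78 → −30 °C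
Reagents that add atoms: none
Why: KN(SiMe3)2 removes a C2 proton (α to the sulfonyl group and allylic) to give the sulfonyl-stabilised allyl anion 35, which displaces bromide at C3 in an intramolecular SN2 reaction and so forms C2–C3. The closest known reaction type is the intramolecular alkylation of sulfone- or sulfide-stabilised allylic carbanions by allylic halides, used to close ten- and fourteen-membered 1,5-diene rings. The ring closes in the 10-exo-tet mode, and slow addition to the base at high dilution keeps it ahead of intermolecular alkylation. The only new stereocentre, C2, is not controlled and need not be, since both epimers give 37 after C–S cleavage. The step needs α- over γ-alkylation of the anion and SN2 over SN2′ at the bromide: γ-attack from C10 or attack at C5 would each close an eight-membered ring through a fully substituted or more hindered carbon, so the normal α-regiochemistry of sulfonyl allyl anions and the ring size both favour the desired path. The two ring-cis alkenes, fixed beforehand, fold C2 and C3 towards each other, and neither alkene nor C6–C9 is touched. Loss of silyloxide from C9 or C14 of the delocalised anion (1,4-elimination) is held back by the low temperature and the poor leaving groups.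

Step 25
Reactants: 36 ten-membered C2 phenyl sulfone
Product: 37 protected ring-cis cyclodeca-1(10),4-diene (6R,7R,8S,9S)
Conditions: PdCl2[Ph2P(CH2)3PPh2] (10 mol %), LiBHEt3 (3 equiv), THF, 0 °C
Reagents that add atoms: none
Why: Palladium-catalysed hydride substitution of an allylic sulfone: zerovalent palladium, formed from the divalent precatalyst and the borohydride, ionises the C2–S bond to a π-allyl complex and hydride is delivered to the less hindered C2 terminus. C1=C10 should keep its position and geometry, and the olefin transposition and β-alkoxide loss that threaten under dissolving-metal conditions are avoided; both C2 epimers converge.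

Step 26
Reactants: 37 protected ring-cis cyclodeca-1(10),4-diene
Product: 38 C8 alcohol (6R,7R,8S,9S)
Conditions: DDQ, CH2Cl2/pH 7 buffer, 0 °C
Reagents that add atoms: none
Why: Oxidative cleavage of the PMB ether through its hemiacetal; silyl ethers and the non-conjugated alkenes are untouched.

Step 27
Reactants: 38 C8 alcohol
Product: 39 C8 methacrylate (6R,7R,8S,9S)
Conditions: methacrylic anhydride, Et3N, DMAP, CH2Cl2, 0 °C → rt
Reagents that add atoms: methacrylic anhydride, CC(=C)C(=O)OC(=O)C(C)=C
Why: DMAP-catalysed acylation of the hindered secondary alcohol; it is done while O9 is still silylated so that no 1,2-acyl migration can occur.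

Step 28
Reactants: 39 C8 methacrylate
Product: 40 C9 alcohol (6R,7R,8S,9S)
Conditions: PPTS (cat.), MeOH/CH2Cl2, 0 °C
Reagents that add atoms: none
Why: Acid-catalysed methanolysis of the secondary TES ether, which is more labile than the TBS ethers; the mildly acidic medium also disfavours migration of the methacrylate to O9.

Step 29
Reactants: 40 C9 alcohol
Product: 41 C8 methacrylate C9 acetate (6R,7R,8S,9S)
Conditions: Ac2O, pyridine, DMAP (cat.), CH2Cl2, 0 °C
Reagents that add atoms: acetic anhydride, CC(=O)OC(C)=O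
Why: DMAP-catalysed acetylation of the allylic alcohol; the conjugated methacrylate on O8 migrates less readily than an acetate would, which is why O9 is acylated last.

Step 30
Reactants: 41 C8 methacrylate C9 acetate
Product: 42 6,12,14-triol with O15 TBDPS ether (6R,7S,8S,9S)
Conditions: HF·pyridine, pyridine, THF, 0 °C → rt
Reagents that add atoms: none
Why: Fluoride cleavage of the three TBS ethers; the primary TBDPS ether is much slower under buffered HF·pyridine and is kept, and the acidic medium limits acyl migration from O8 and O9.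

Step 31
Reactants: 42 6,12,14-triol
Product: 45 15-O-TBDPS ether of the target (6R,7S,8S,9S), via hydroxy dialdehyde 43 (not isolated), via lactol 44 (not isolated)
Conditions: TEMPO (20 mol %), PhI(OAc)2 (3.5 equiv), CH2Cl2, rt
Reagents that add atoms: none
Why: Oxoammonium oxidation selective for primary alcohols: C14–OH gives the enal, and C12–OH gives a 2-substituted acrolein that is trapped by C6–OH as the γ-lactol and oxidised again to the α-methylene-γ-butyrolactone. Because O8 is already acylated, only the 6,12-lactone can form, and its trans fusion is fixed by C6 and C7.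

Step 32
Reactants: 45 15-O-TBDPS ether of the target
Product: 46 CNP0147326.4
Conditions: HF·pyridine, THF, 0 °C → rt
Reagents that add atoms: none
Why: Acidic fluoride removes the primary TBDPS ether without base, so that the enal, the α-methylene lactone and the two esters are not exposed to alkoxide or free fluoride.

## Compound list

1 | but-2-yne-1,4-diol | OCC#CCO | starting material
2 | 4-(PMB-oxy)but-2-yn-1-ol | OCC#CCOCc1ccc(OC)cc1 | intermediate
3 | (E)-4-(PMB-oxy)but-2-en-1-ol | OC/C=C/COCc1ccc(OC)cc1 | intermediate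
4 | [(2R,3R)-3-(PMB-oxymethyl)oxiran-2-yl]methanol | OC[C@H]1O[C@@H]1COCc1ccc(OC)cc1 | intermediate
5 | 2-bromoprop-2-en-1-ol | OCC(Br)=C | starting material
6 | 2-bromoallyl TBS ether | C=C(Br)CO[Si](C)(C)C(C)(C)C | intermediate
7 | [3-(TBS-oxy)prop-1-en-2-yl]lithium (not isolated) | [Li]C(=C)CO[Si](C)(C)C(C)(C)C | intermediate
8 | (2S,3S)-2-[3-(TBS-oxy)prop-1-en-2-yl]-4-(PMB-oxy)butane-1,3-diol (C6–C9 with C11–C13) | OC[C@H](C(=C)CO[Si](C)(C)C(C)(C)C)[C@H](O)COCc1ccc(OC)cc1 | intermediate
9 | (2S)-3-(TBS-oxymethyl)-2-[(4S)-2-(4-methoxyphenyl)-1,3-dioxolan-4-yl]but-3-en-1-ol (acetal epimers) | OC[C@H](C(=C)CO[Si](C)(C)C(C)(C)C)[C@H]1COC(c2ccc(OC)cc2)O1 | intermediate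
10 | (2R)-3-(TBS-oxymethyl)-2-[(4S)-2-(4-methoxyphenyl)-1,3-dioxolan-4-yl]but-3-enal (C6 aldehyde) | O=C[C@H](C(=C)CO[Si](C)(C)C(C)(C)C)[C@H]1COC(c2ccc(OC)cc2)O1 | intermediate
11 | prop-2-yn-1-ol | C#CCO | starting material
12 | TBDPS prop-2-yn-1-yl ether | C#CCO[Si](c1ccccc1)(c1ccccc1)C(C)(C)C | intermediate
13 | [3-(TBDPS-oxy)prop-1-yn-1-yl]lithium (not isolated) | [Li]C#CCO[Si](c1ccccc1)(c1ccccc1)C(C)(C)C | intermediate
14 | (6S,7S,8S)-propargylic alcohol: TBDPSO–C15H2–C4≡C5–C6H(OH)–C7H[C(=CH2)CH2OTBS]–C8H–C9H2, O8/O9 as 4-methoxybenzylidene acetal | CC(C)(C)[Si](c1ccccc1)(c1ccccc1)OCC#C[C@@H](O)[C@H](C(=C)CO[Si](C)(C)C(C)(C)C)[C@H]1COC(c2ccc(OC)cc2)O1 | intermediate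
15 | sodium salt of the cyclic alkenylalanate O6–Al–C4 from 14 (not isolated) | [Na+].COCCO[Al-]1(OCCOC)O[C@@H]([C@H](C(=C)CO[Si](C)(C)C(C)(C)C)[C@H]2COC(c3ccc(OC)cc3)O2)C=C1CO[Si](c1ccccc1)(c1ccccc1)C(C)(C)C | intermediate
16 | (6S,7S,8S)-(Z)-C4 iodide (iodine cis to C6) with free C6 hydroxyl, rest as 14 | I/C(CO[Si](c1ccccc1)(c1ccccc1)C(C)(C)C)=C\[C@@H](O)[C@H](C(=C)CO[Si](C)(C)C(C)(C)C)[C@H]1COC(c2ccc(OC)cc2)O1 | intermediate
17 | (6S,7R,8S)-C6 TBS ether of 16 | I/C(CO[Si](c1ccccc1)(c1ccccc1)C(C)(C)C)=C\[C@@H](O[Si](C)(C)C(C)(C)C)[C@H](C(=C)CO[Si](C)(C)C(C)(C)C)[C@H]1COC(c2ccc(OC)cc2)O1 | intermediate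
18 | (6S,7R,8S)-C4 iodide, O6 TBS, O8 PMB, C9 primary alcohol | I/C(CO[Si](c1ccccc1)(c1ccccc1)C(C)(C)C)=C\[C@@H](O[Si](C)(C)C(C)(C)C)[C@H](C(=C)CO[Si](C)(C)C(C)(C)C)[C@H](OCc1ccc(OC)cc1)CO | intermediate
19 | (6S,7R,8S)-C9 aldehyde of 18 | I/C(CO[Si](c1ccccc1)(c1ccccc1)C(C)(C)C)=C\[C@@H](O[Si](C)(C)C(C)(C)C)[C@H](C(=C)CO[Si](C)(C)C(C)(C)C)[C@H](OCc1ccc(OC)cc1)C=O | intermediate
20 | 4-(TBS-oxy)but-2-yn-1-ol | OCC#CCO[Si](C)(C)C(C)(C)C | intermediate
21 | sodium salt of the cyclic alkenylalanate from 20 (not isolated) | [Na+].COCCO[Al-]1(OCCOC)OCC=C1CO[Si](C)(C)C(C)(C)C | intermediate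
22 | (Z)-4-(TBS-oxy)-3-iodobut-2-en-1-ol (C2–C1=C10(I)–C14) | I/C(CO[Si](C)(C)C(C)(C)C)=C\CO | intermediate
23 | (Z)-1-(TES-oxy)-4-(TBS-oxy)-3-iodobut-2-ene | I/C(CO[Si](C)(C)C(C)(C)C)=C\CO[Si](CC)(CC)CC | intermediate
24 | alkenyllithium from 23, lithium cis to C2 (not isolated) | [Li]/C(CO[Si](C)(C)C(C)(C)C)=C\CO[Si](CC)(CC)CC | intermediate
25 | (6S,7R,8S,9S)-C9 alcohol: C4 iodide, O6/O12/O14 TBS, O8 PMB, O2 TES, O15 TBDPS | I/C(CO[Si](c1ccccc1)(c1ccccc1)C(C)(C)C)=C\[C@@H](O[Si](C)(C)C(C)(C)C)[C@H](C(=C)CO[Si](C)(C)C(C)(C)C)[C@H](OCc1ccc(OC)cc1)[C@@H](O)/C(CO[Si](C)(C)C(C)(C)C)=C\CO[Si](CC)(CC)CC | intermediate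
26 | (6S,7R,8S,9S)-C9 TES ether of 25 | I/C(CO[Si](c1ccccc1)(c1ccccc1)C(C)(C)C)=C\[C@@H](O[Si](C)(C)C(C)(C)C)[C@H](C(=C)CO[Si](C)(C)C(C)(C)C)[C@H](OCc1ccc(OC)cc1)[C@@H](O[Si](CC)(CC)CC)/C(CO[Si](C)(C)C(C)(C)C)=C\CO[Si](CC)(CC)CC | intermediate
27 | (6R,7R,8S,9S)-C3 methyl ester (CO2Me on C4 cis to C6), O2 TES | COC(=O)/C(CO[Si](c1ccccc1)(c1ccccc1)C(C)(C)C)=C\[C@@H](O[Si](C)(C)C(C)(C)C)[C@H](C(=C)CO[Si](C)(C)C(C)(C)C)[C@H](OCc1ccc(OC)cc1)[C@@H](O[Si](CC)(CC)CC)/C(CO[Si](C)(C)C(C)(C)C)=C\CO[Si](CC)(CC)CC | intermediate
28 | (6R,7R,8S,9S)-C3 methyl ester with free C2 hydroxyl | COC(=O)/C(CO[Si](c1ccccc1)(c1ccccc1)C(C)(C)C)=C\[C@@H](O[Si](C)(C)C(C)(C)C)[C@H](C(=C)CO[Si](C)(C)C(C)(C)C)[C@H](OCc1ccc(OC)cc1)[C@@H](O[Si](CC)(CC)CC)/C(CO[Si](C)(C)C(C)(C)C)=C\CO | intermediate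
29 | sodium benzenesulfinate | [Na+].[O-]S(=O)c1ccccc1 | starting material
30 | C2 mesylate of 28 (not isolated) | COC(=O)/C(CO[Si](c1ccccc1)(c1ccccc1)C(C)(C)C)=C\[C@@H](O[Si](C)(C)C(C)(C)C)[C@H](C(=C)CO[Si](C)(C)C(C)(C)C)[C@H](OCc1ccc(OC)cc1)[C@@H](O[Si](CC)(CC)CC)/C(CO[Si](C)(C)C(C)(C)C)=C\COS(C)(=O)=O | intermediate
31 | (6R,7R,8S,9S)-C2 phenyl sulfone C3 methyl ester | COC(=O)/C(CO[Si](c1ccccc1)(c1ccccc1)C(C)(C)C)=C\[C@@H](O[Si](C)(C)C(C)(C)C)[C@H](C(=C)CO[Si](C)(C)C(C)(C)C)[C@H](OCc1ccc(OC)cc1)[C@@H](O[Si](CC)(CC)CC)/C(CO[Si](C)(C)C(C)(C)C)=C\CS(=O)(=O)c1ccccc1 | intermediate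
32 | (6R,7R,8S,9S)-C2 phenyl sulfone C3 allylic alcohol | OC/C(CO[Si](c1ccccc1)(c1ccccc1)C(C)(C)C)=C\[C@@H](O[Si](C)(C)C(C)(C)C)[C@H](C(=C)CO[Si](C)(C)C(C)(C)C)[C@H](OCc1ccc(OC)cc1)[C@@H](O[Si](CC)(CC)CC)/C(CO[Si](C)(C)C(C)(C)C)=C\CS(=O)(=O)c1ccccc1 | intermediate
33 | C3 mesylate of 32 (not isolated) | CS(=O)(=O)OC/C(CO[Si](c1ccccc1)(c1ccccc1)C(C)(C)C)=C\[C@@H](O[Si](C)(C)C(C)(C)C)[C@H](C(=C)CO[Si](C)(C)C(C)(C)C)[C@H](OCc1ccc(OC)cc1)[C@@H](O[Si](CC)(CC)CC)/C(CO[Si](C)(C)C(C)(C)C)=C\CS(=O)(=O)c1ccccc1 | intermediate
34 | acyclic C2 phenyl sulfone C3 bromide (6R,7R,8S,9S): O6/O12/O14 TBS, O8 PMB, O9 TES, O15 TBDPS, both alkenes ring-cis type | BrC/C(CO[Si](c1ccccc1)(c1ccccc1)C(C)(C)C)=C\[C@@H](O[Si](C)(C)C(C)(C)C)[C@H](C(=C)CO[Si](C)(C)C(C)(C)C)[C@H](OCc1ccc(OC)cc1)[C@@H](O[Si](CC)(CC)CC)/C(CO[Si](C)(C)C(C)(C)C)=C\CS(=O)(=O)c1ccccc1 | intermediate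
35 | potassium salt of the C2 sulfonyl allyl anion of 34 (not isolated) | [K+].BrC/C(CO[Si](c1ccccc1)(c1ccccc1)C(C)(C)C)=C\[C@@H](O[Si](C)(C)C(C)(C)C)[C@H](C(=C)CO[Si](C)(C)C(C)(C)C)[C@H](OCc1ccc(OC)cc1)[C@@H](O[Si](CC)(CC)CC)/C(CO[Si](C)(C)C(C)(C)C)=C\[CH-]S(=O)(=O)c1ccccc1 | intermediate
36 | ten-membered C2 phenyl sulfone (6R,7R,8S,9S; C2 epimers), protecting groups as in 34 | C1/C(CO[Si](c2ccccc2)(c2ccccc2)C(C)(C)C)=C\[C@@H](O[Si](C)(C)C(C)(C)C)[C@H](C(=C)CO[Si](C)(C)C(C)(C)C)[C@H](OCc2ccc(OC)cc2)[C@@H](O[Si](CC)(CC)CC)/C(CO[Si](C)(C)C(C)(C)C)=C\C1S(=O)(=O)c1ccccc1 | intermediate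
37 | protected ring-cis cyclodeca-1(10),4-diene (6R,7R,8S,9S): O6/O12/O14 TBS, O8 PMB, O9 TES, O15 TBDPS | C1/C(CO[Si](c2ccccc2)(c2ccccc2)C(C)(C)C)=C\[C@@H](O[Si](C)(C)C(C)(C)C)[C@H](C(=C)CO[Si](C)(C)C(C)(C)C)[C@H](OCc2ccc(OC)cc2)[C@@H](O[Si](CC)(CC)CC)/C(CO[Si](C)(C)C(C)(C)C)=C\C1 | intermediate
38 | C8 alcohol of 37 (6R,7R,8S,9S) | C1/C(CO[Si](c2ccccc2)(c2ccccc2)C(C)(C)C)=C\[C@@H](O[Si](C)(C)C(C)(C)C)[C@H](C(=C)CO[Si](C)(C)C(C)(C)C)[C@H](O)[C@@H](O[Si](CC)(CC)CC)/C(CO[Si](C)(C)C(C)(C)C)=C\C1 | intermediate
39 | C8 methacrylate, O9 TES (6R,7R,8S,9S) | C1/C(CO[Si](c2ccccc2)(c2ccccc2)C(C)(C)C)=C\[C@@H](O[Si](C)(C)C(C)(C)C)[C@H](C(=C)CO[Si](C)(C)C(C)(C)C)[C@H](OC(=O)C(C)=C)[C@@H](O[Si](CC)(CC)CC)/C(CO[Si](C)(C)C(C)(C)C)=C\C1 | intermediate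
40 | C8 methacrylate, C9 alcohol (6R,7R,8S,9S) | C1/C(CO[Si](c2ccccc2)(c2ccccc2)C(C)(C)C)=C\[C@@H](O[Si](C)(C)C(C)(C)C)[C@H](C(=C)CO[Si](C)(C)C(C)(C)C)[C@H](OC(=O)C(C)=C)[C@@H](O)/C(CO[Si](C)(C)C(C)(C)C)=C\C1 | intermediate
41 | C8 methacrylate, C9 acetate, O6/O12/O14 TBS, O15 TBDPS (6R,7R,8S,9S) | C1/C(CO[Si](c2ccccc2)(c2ccccc2)C(C)(C)C)=C\[C@@H](O[Si](C)(C)C(C)(C)C)[C@H](C(=C)CO[Si](C)(C)C(C)(C)C)[C@H](OC(=O)C(C)=C)[C@@H](OC(C)=O)/C(CO[Si](C)(C)C(C)(C)C)=C\C1 | intermediate
42 | 6,12,14-triol, C8 methacrylate, C9 acetate, O15 TBDPS (6R,7S,8S,9S) | C1/C(CO[Si](c2ccccc2)(c2ccccc2)C(C)(C)C)=C\[C@@H](O)[C@H](C(=C)CO)[C@H](OC(=O)C(C)=C)[C@@H](OC(C)=O)/C(CO)=C\C1 | intermediate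
43 | C12,C14-dialdehyde with free C6 hydroxyl (not isolated) | C1/C(CO[Si](c2ccccc2)(c2ccccc2)C(C)(C)C)=C\[C@@H](O)[C@H](C(=C)C=O)[C@H](OC(=O)C(C)=C)[C@@H](OC(C)=O)/C(C=O)=C\C1 | intermediate
44 | 6,12-lactol C14 aldehyde (C12 epimers; not isolated) | C1/C(CO[Si](c2ccccc2)(c2ccccc2)C(C)(C)C)=C\[C@H]2OC(O)C(=C)[C@@H]2[C@H](OC(=O)C(C)=C)[C@@H](OC(C)=O)/C(C=O)=C\C1 | intermediate
45 | 15-O-TBDPS ether of the target (6R,7S,8S,9S) | C1/C(CO[Si](c2ccccc2)(c2ccccc2)C(C)(C)C)=C\[C@H]2OC(=O)C(=C)[C@@H]2[C@H](OC(=O)C(C)=C)[C@@H](OC(C)=O)/C(C=O)=C\C1 | intermediate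
46 | CNP0147326.4: (6R,7S,8S,9S)-9-acetoxy-14-oxo-15-hydroxy-8-methacryloyloxy-germacra-1(10),4,11(13)-trien-12,6-olide, both ring alkenes ring-cis | C=C(C)C(=O)O[C@H]1[C@H]2C(=C)C(=O)O[C@@H]2/C=C(/CO)CC/C=C(/C=O)[C@@H]1OC(C)=O | target

## Step count and risk

Total step count: 32 steps. Longest linear sequence: 27 steps (1–3, 5–7, 9–13, 17–32, from 1 to 46).

Least certain steps:

Step 24 (key step). What may go wrong is loss of silyloxide from C9 or C14 of the delocalised anion (1,4-elimination to a sulfonyl diene) if the ten-membered closure is slow, and intermolecular alkylation if dilution is insufficient. The fallback reverses the roles of the two termini for the same C2–C3 bond; the anion then spans C3–C5 and has only one β-oxygen (O6). It sets out from 27 and comes back at 37. Reduction of 27 with i-Bu2AlH would give the C3 allylic alcohol F1. Mesylation would give the C3 mesylate F2, which PhSO2Na would convert into the C3 phenyl sulfone F3. PPTS in methanol would free the C2 alcohol F4, and CBr4/PPh3 would give the C2 bromide F5. KN(SiMe3)2 at high dilution would close the ten-membered C3 sulfone F6, and the same palladium hydride desulfonylation would give 37.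

Step 9. What may go wrong is poor facial selectivity at C6, because the alkenyl branch and the dioxolane carbon compete for the role of large group, and base-induced movement of the C11=C13 alkene into conjugation with the aldehyde. The fallback sets C6 by reagent control; it sets out from 14 obtained as a C6 epimer mixture and comes back at 14. Dess–Martin oxidation of the mixture would give the C6 ynone F7, and transfer hydrogenation with RuCl[(S,S)-TsDPEN](p-cymene) in i-PrOH, which for alkynyl ketones should deliver the (S)-carbinol, would return the 6S alcohol 14.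

Step 17. What may go wrong is loss of silyloxide from the alkenyllithium 24 (allene formation) before transmetalation, and erosion of chelation control by the bulky alkenylmagnesium reagent. The fallback avoids the lithium reagent and sets C9 by reagent control; it sets out from 19 and 23 and comes back at 25. Coupling with CrCl2 and catalytic NiCl2 in DMF would give 25 together with its C9 epimer F8. Dess–Martin oxidation of the mixture would give the C9 enone F9. Reduction with the (S)-2-methyl-CBS-oxazaborolidine and catecholborane, with the α-branched alkenyl group as the large substituent, should give 25.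

Step 25. What may go wrong is hydride delivery to the C10 terminus of the π-allyl intermediate (alkene transposition) or syn–anti isomerisation that erodes the C1=C10 geometry. The fallback replaces the two-electron palladium pathway by single-electron C–S cleavage with Na/Hg (6% Na) and Na2HPO4 in MeOH/THF at −20 °C. It sets out from 36 and comes back at 37, and makes no new compound.

Step 28. What may go wrong is that the methanolysis does not stop at the secondary TES ether and also removes the primary allylic TBS ethers on O12 and O14. The fallback gives up this selectivity; it sets out from 39 and comes back at 45. HF·pyridine would remove the TES and the three TBS groups together to give the 6,9,12,14-tetraol F10. TEMPO/PhI(OAc)2, which oxidises the two primary allylic alcohols faster than the hindered secondary C9 alcohol, would give the 9-hydroxy lactone enal F11. Acetylation with Ac2O and pyridine would give 45.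

## Further compounds

F1 | step 24 | C3 allylic alcohol with O2 TES ether, from 27 | OC/C(CO[Si](c1ccccc1)(c1ccccc1)C(C)(C)C)=C\[C@@H](O[Si](C)(C)C(C)(C)C)[C@H](C(=C)CO[Si](C)(C)C(C)(C)C)[C@H](OCc1ccc(OC)cc1)[C@@H](O[Si](CC)(CC)CC)/C(CO[Si](C)(C)C(C)(C)C)=C\CO[Si](CC)(CC)CC
F2 | step 24 | C3 mesylate of F1 | CS(=O)(=O)OC/C(CO[Si](c1ccccc1)(c1ccccc1)C(C)(C)C)=C\[C@@H](O[Si](C)(C)C(C)(C)C)[C@H](C(=C)CO[Si](C)(C)C(C)(C)C)[C@H](OCc1ccc(OC)cc1)[C@@H](O[Si](CC)(CC)CC)/C(CO[Si](C)(C)C(C)(C)C)=C\CO[Si](CC)(CC)CC
F3 | step 24 | C3 phenyl sulfone with O2 TES ether | O=S(=O)(c1ccccc1)C/C(CO[Si](c1ccccc1)(c1ccccc1)C(C)(C)C)=C\[C@@H](O[Si](C)(C)C(C)(C)C)[C@H](C(=C)CO[Si](C)(C)C(C)(C)C)[C@H](OCc1ccc(OC)cc1)[C@@H](O[Si](CC)(CC)CC)/C(CO[Si](C)(C)C(C)(C)C)=C\CO[Si](CC)(CC)CC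
F4 | step 24 | C3 phenyl sulfone C2 alcohol | O=S(=O)(c1ccccc1)C/C(CO[Si](c1ccccc1)(c1ccccc1)C(C)(C)C)=C\[C@@H](O[Si](C)(C)C(C)(C)C)[C@H](C(=C)CO[Si](C)(C)C(C)(C)C)[C@H](OCc1ccc(OC)cc1)[C@@H](O[Si](CC)(CC)CC)/C(CO[Si](C)(C)C(C)(C)C)=C\CO
F5 | step 24 | C3 phenyl sulfone C2 bromide | O=S(=O)(c1ccccc1)C/C(CO[Si](c1ccccc1)(c1ccccc1)C(C)(C)C)=C\[C@@H](O[Si](C)(C)C(C)(C)C)[C@H](C(=C)CO[Si](C)(C)C(C)(C)C)[C@H](OCc1ccc(OC)cc1)[C@@H](O[Si](CC)(CC)CC)/C(CO[Si](C)(C)C(C)(C)C)=C\CBr
F6 | step 24 | ten-membered C3 phenyl sulfone (C3 epimers) | O=S(=O)(c1ccccc1)C1/C(CO[Si](c2ccccc2)(c2ccccc2)C(C)(C)C)=C\[C@@H](O[Si](C)(C)C(C)(C)C)[C@H](C(=C)CO[Si](C)(C)C(C)(C)C)[C@H](OCc2ccc(OC)cc2)[C@@H](O[Si](CC)(CC)CC)/C(CO[Si](C)(C)C(C)(C)C)=C\C1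
F7 | step 9 | C6 ynone from the epimers of 14 | CC(C)(C)[Si](c1ccccc1)(c1ccccc1)OCC#CC(=O)[C@H](C(=C)CO[Si](C)(C)C(C)(C)C)[C@H]1COC(c2ccc(OC)cc2)O1
F8 | step 17 | C9 epimer of 25 | I/C(CO[Si](c1ccccc1)(c1ccccc1)C(C)(C)C)=C\[C@@H](O[Si](C)(C)C(C)(C)C)[C@H](C(=C)CO[Si](C)(C)C(C)(C)C)[C@H](OCc1ccc(OC)cc1)[C@H](O)/C(CO[Si](C)(C)C(C)(C)C)=C\CO[Si](CC)(CC)CC
F9 | step 17 | C9 enone | I/C(CO[Si](c1ccccc1)(c1ccccc1)C(C)(C)C)=C\[C@@H](O[Si](C)(C)C(C)(C)C)[C@H](C(=C)CO[Si](C)(C)C(C)(C)C)[C@H](OCc1ccc(OC)cc1)C(=O)/C(CO[Si](C)(C)C(C)(C)C)=C\CO[Si](CC)(CC)CC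
F0 | step 25 | none | none
F10 | step 28 | 6,9,12,14-tetraol with C8 methacrylate and O15 TBDPS ether | C1/C(CO[Si](c2ccccc2)(c2ccccc2)C(C)(C)C)=C\[C@@H](O)[C@H](C(=C)CO)[C@H](OC(=O)C(C)=C)[C@@H](O)/C(CO)=C\C1
F11 | step 28 | 9-hydroxy 6,12-lactone C14 enal with C8 methacrylate and O15 TBDPS ether | C1/C(CO[Si](c2ccccc2)(c2ccccc2)C(C)(C)C)=C\[C@H]2OC(=O)C(=C)[C@@H]2[C@H](OC(=O)C(C)=C)[C@@H](O)/C(C=O)=C\C1
A1 | alternative 1 | tricarbonylchromium complex of 3-(PMB-oxymethyl)tropone | O=C1C=C(COCc2ccc(OC)cc2)C=CC=C1.[Cr].[C-]#[O+].[C-]#[O+].[C-]#[O+]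
A2 | alternative 1 | methyl (E)-4-(TBS-oxy)-3-[1-(trimethylsilyloxy)vinyl]but-3-enoate (C5–C8 diene) | C=C(O[Si](C)(C)C)/C(CC(=O)OC)=C/O[Si](C)(C)C(C)(C)C
A3 | alternative 1 | bicyclo[4.4.1]undecatrienone with C15 ketone bridge | O=C1[C@@H]2C=CC=C(COCc3ccc(OC)cc3)[C@H]1[C@@H](O[Si](C)(C)C(C)(C)C)C(CC(=O)OC)=C(O[Si](C)(C)C)C2
A4 | alternative 2 | C6 aldehyde with C7 acetate arm, O8 TES, O9 PMB | O=C[C@H](CC(=O)OC)[C@H](O[Si](CC)(CC)CC)COCc1ccc(OC)cc1
A5 | alternative 2 | [2-(1,3-dioxolan-2-yl)ethyl]zinc iodide | I[Zn]CCC1OCCO1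
A6 | alternative 2 | acyclic allylic alcohol C1–C9 with ring-cis-type C4=C5 alkene | C1COC(O1)CC/C(CO[Si](c1ccccc1)(c1ccccc1)C(C)(C)C)=C\[C@@H](O)[C@H](CC(=O)OC)[C@H](O[Si](CC)(CC)CC)COCc1ccc(OC)cc1
A7 | alternative 3 | bicyclic C1–C6 epoxy C10-ketone (epoxide carbons unspecified) | COC(=O)C[C@@H]1[C@H](O[Si](C)(C)C(C)(C)C)[C@@H](OCc2ccc(OC)cc2)C(=O)C23CCC(CO[Si](c4ccccc4)(c4ccccc4)C(C)(C)C)=CC12O3
A8 | alternative 3 | protected cyclodec-4-en-1(10)-yn-6-one | COC(=O)C[C@H]1C(=O)/C=C(/CO[Si](c2ccccc2)(c2ccccc2)C(C)(C)C)CCC#C[C@H](OCc2ccc(OC)cc2)[C@H]1O[Si](C)(C)C(C)(C)C
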